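Slowness was my way in: in this flask the substrate drains far more slowly than the gas enters.

substrate 0.059 M; gas phase 5.4 mM (held); time 20 h

1. how much target and crystals together there is at 20 h, in percent of the substrate charged
2. concentration of dissolved gas in solution at 20 h, in percent of saturation

- amounts and yields of target count crystals too
- given per volume of solution although it is solid: crystals
- at the start none of the gas is dissolved
- run time (flask): 20 h

    gas phase ⇌ dissolved gas, rate k1*(csat - [dissolved gas]) (k1 = 22 /h, csat = 5.4 mM)
    substrate + dissolved gas → target (k2 = 20 /M/h)
    dissolved gas + target → over-reacted product (k3 = 53 /M/h)
    substrate → decomposition product (k4 = 7.0 × 10⁻⁵ /h)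
    crystals ⇌ target, rate k5*(cs5 - [target]) while solid is left; crystals form when [target] > cs5 (cs5 = 1.4 mM, k5 = 7.4 /h)
    dissolved gas → decomposed reagent (k6 = 0.11 /h)

I began with the gas. Transfer refills the solution at 22 /h, while the full charge of substrate spends dissolved gas at 1.18 /h. So I held the gas at saturation, which makes substrate loss pseudo-first-order. On that view I counted 2.16 turnovers for this flask, a turnover count being the target-forming rate constant times the saturation concentration times the time. By my reckoning that left 11.5% of the charge as substrate. Substrate decomposition took 0.140%, and I dropped it.

Next I reckoned the loss. I held dissolved target at its solubility, 2.37% of the charge. Over-reaction then burned 6.29% of the charge per turnover, and the yield came to 74.9%.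

That solubility was the weak link: in the scheme, crystals form when dissolved target stands above it. I took the whole converted fraction as crystallising at 7.4 /h. The excess needed for that growth burned a further 3.42%. I committed to 71.5%. With the remaining sinks set against transfer at the end, I put the gas at 98.6%.

The forecast gave 72%, a little above my yield, and 98.5%. Its ground was that “Gas transfer is far faster than gas consumption”.

The simulation gave 71.9% and 98.5%.

The yield of this flask rests on the low solubility of target together with the time given. The run without that low solubility gave 7.49% against 71.9%, and this flask read at 200 h gave 0%. The count carries to the same flask read at 2.0 d. There it stands at 5.18 turnovers and leaves 0.561% as substrate, and that flask held 0.62%.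

(All constants are those of an exercise; the run is a simulation.)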